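I could not get more target out of the flask than the coupling partner that self-condensation spared, since each target costs one of it.

substrate 0.097 M; coupling partner 0.107 M; initiator 7.0 mM; radical scavenger 0.19 mM; time 15 h

    initiator → 2 initiating radical (k1 = 1.36 × 10⁻⁴ min⁻¹)
    substrate + initiating radical → capped initiator + first chain carrier (k2 = 8.29 × 10⁶ L mol⁻¹ s⁻¹)
    coupling partner + first chain carrier → target + second chain carrier (k3 = 8.69 × 10⁵ L mol⁻¹ s⁻¹)
    substrate + second chain carrier → by-product + first chain carrier (k4 = 83400 L mol⁻¹ s⁻¹)
    2 second chain carrier → ended chains A (k5 = 5.6 × 10⁷ L mol⁻¹ s⁻¹)
    2 first chain carrier → ended chains B (k6 = 1.5 × 10⁹ L mol⁻¹ s⁻¹)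
    second chain carrier + radical scavenger → ended chains C (k7 = 5.28 × 10⁸ L mol⁻¹ s⁻¹)
    2 coupling partner → self-condensation product (k8 = 0.0178 L mol⁻¹ min⁻¹)
    substrate ⇌ dormant form (K9 = 1.3, k9 = 0.351 min⁻¹)

- a species is counted by the substrate in it: one ended chains B counts as two
- two of one species on the left: rate k times its square, two consumed each time
- what has gone from substrate into another species counts as reacted, even if it can come back
- run time (flask): 15 h

* share of the substrate used up at 15 h
* target at 15 h, in percent of the substrate charged

The choice for the next run was whether to cut the initiator to 0.0042 M, because its half-life of 85 h is longer than the run of 15 h, and 88.5% of its charge stays unspent. So I asked what the initiator buys.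

The radical scavenger catches the second chain carrier at a pseudo-first-order rate of 1.00 × 10⁵ s⁻¹, while even the full substrate charge catches it at 8090 s⁻¹. I therefore took each radical to cost one scavenger, and no chain to run until the 0.19 mM was spent. This induction period is the scavenger charge divided by the radical supply, two per initiator decomposed, and it came to 99.8 min.

By my reckoning, second-order self-condensation brought the coupling partner down to 0.0775 M in that time. I carried this amount as the spared partner S, the coupling partner standing when the delay ends. It lay below the substrate charge, which made the coupling partner the limiting reagent.

I took termination of the second chain carrier to balance the radical supply, and on that estimate the substrate pool, free plus dormant, halves in 18.9 min, shorter than the 13.3 h remaining. So I reckoned target as S over the substrate charge, 79.9%. One substrate goes per target and the rest of the pool stands at 1.3 dormant for each free, which gave conversion 91.3%. In this reckoning a smaller initiator charge, the other charges held, lengthens the delay and lowers S, so I kept the charge.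

The forecast stood lower on target, at 76% (68% to 83%), with conversion 90.5% (87% to 94%), holding that the scavenger “holds the chain back for about 100 min”.

The flask gave conversion 90.9% and target 77.6%. At 1.93 h the step making target took coupling partner 38 times as fast as self-condensation, and the 0.0159 M of self-condensation product at 15.0 h holds 0.0318 M of partner, against the 0.0295 M that S wrote off. In the flask with 0.0042 M of initiator the delay comes to 166 min and S to 0.0655 M, which is 67.5% of the substrate charged, and that flask gave target 65.7%.

(The rate constants are invented; the result is computed.)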